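**Plan**
Retrosynthesis: the C2 and C6 bromines are taken off first, the C3 hydroxyl is masked as a methyl ether, and the C1–CH2 and CH2–S bonds are then cut together, leading to 2-bromo-6-methoxyphenol 1, formaldehyde 2 and sodium methanesulfinate 3.
Forward: 1, 2 and 3 are joined in one pot through benzyl alcohol 4 and para-quinone methide 5 to the benzyl methyl sulfone 6; ether cleavage via borate 7 gives catechol 8; bromination at C6 (9) and then at C2 gives the target 10.
Enabling feature: in the benzene ring, C1 (bearing CH2SO2CH3) is para to the C4 hydroxyl, and both carbons ortho to that hydroxyl, C3 (oxygen) and C5 (bromine), are already substituted, so a one-carbon electrophile directed by the C4 phenoxide can enter only at C1.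
Rings: the benzene ring is bought with 1 and no ring is closed anywhere in the route.
Stereochemistry: the target has no stereocentre, so none has to be set or protected.

Key step: step 1

Remark: ring positions of all intermediates are named with the target's numbering (C1 CH2SO2CH3, C2 Br, C3 OH, C4 OH, C5 Br, C6 Br); 1, 2 (as paraformaldehyde) and 3 are assumed to be purchased.

**Step 1**
Reactants: 1 2-bromo-6-methoxyphenol; 2 formaldehyde (charged as paraformaldehyde); 3 sodium methanesulfinate
Product: 6 3-bromo-4-hydroxy-5-methoxybenzyl methyl sulfone, via benzyl alcohol 4 (not isolated), via para-quinone methide 5 (not isolated)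
Conditions: (CH2O)n (3 equiv), NaOH (1.1 equiv), H2O, 25 to 40 °C; then CH3SO2Na (5 equiv), HCO2H–H2O, 50 °C
Reagents that add atoms: none
Why: In aqueous NaOH the phenoxide of 1 adds to formaldehyde at C1 (Lederer–Manasse hydroxymethylation) to give benzyl alcohol 4; on acidification with formic acid 4 loses water to para-quinone methide 5, and methanesulfinate adds 1,6 through sulfur, so that rearomatisation delivers sulfone 6 with the C1–CH2 and CH2–S bonds made in one flask. The closest known reaction type is the Mannich-type three-component sulfonylmethylation of phenols and naphthols with an aldehyde and a sulfinic acid, together with the sulfinate capture of 4-hydroxybenzyl alcohols. No ring is closed and no stereocentre is formed. The step needs attack at C1 only, and the substrate secures it: the phenoxide directs ortho and para, both ortho carbons already carry the methoxy group (C3) and bromine (C5), and in base the phenoxide far outweighs the methoxy group, which could otherwise steer an acid-mediated attack to C6. Sulfur versus oxygen alkylation of the ambident sulfinate is settled thermodynamically, because a sulfinate ester re-ionises to 5 in the acidic medium whereas the sulfone does not. Diarylmethane formation is held back by excess formaldehyde in the basic stage and by excess CH3SO2Na in the acidic stage.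

**Step 2**
Reactants: 6 3-bromo-4-hydroxy-5-methoxybenzyl methyl sulfone
Product: 8 3-bromo-4,5-dihydroxybenzyl methyl sulfone, via cyclic bromoborate 7 (not isolated)
Conditions: BBr3 (3 equiv), CH2Cl2, −78 to 0 °C; then H2O, 0 °C
Reagents that add atoms: none
Why: BBr3 cleavage of an aryl methyl ether should proceed readily here because the neighbouring C4 phenol binds boron, bromide removes the methyl group as CH3Br, and the resulting cyclic borate 7 hydrolyses on quench, while the sulfone and aryl bromide are inert and the cold, base-free work-up avoids sulfinate elimination from the 4-hydroxybenzyl sulfone.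

**Step 3**
Reactants: 8 3-bromo-4,5-dihydroxybenzyl methyl sulfone
Product: 10 2,3,6-tribromo-4,5-dihydroxybenzyl methyl sulfone, via dibromocatechol sulfone 9 (not isolated)
Conditions: Br2 (2.3 equiv), AcOH, 20 to 45 °C, dark; then aq Na2S2O4
Reagents that add atoms: bromine, BrBr
Why: Electrophilic aromatic bromination of a catechol should work because the C3 hydroxyl activates exactly the two free positions, C6 (para, expected first) and then C2 (ortho), while acetic acid keeps the catechol un-ionised and the dithionite quench returns any ortho-quinone to the catechol.

**Compound list**
1 | 2-bromo-6-methoxyphenol | COc1cccc(Br)c1O | starting material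
2 | formaldehyde (used as paraformaldehyde) | C=O | starting material
3 | sodium methanesulfinate | CS(=O)[O-].[Na+] | starting material
4 | 3-bromo-4-hydroxy-5-methoxybenzyl alcohol | OCc1cc(Br)c(O)c(OC)c1 | intermediate
5 | 2-bromo-6-methoxy-4-methylidenecyclohexa-2,5-dien-1-one | C=C1C=C(Br)C(=O)C(OC)=C1 | intermediate
6 | 3-bromo-4-hydroxy-5-methoxybenzyl methyl sulfone | CS(=O)(=O)Cc1cc(Br)c(O)c(OC)c1 | intermediate
7 | 2,4-dibromo-6-[(methylsulfonyl)methyl]-1,3,2-benzodioxaborole | CS(=O)(=O)Cc1cc(Br)c2OB(Br)Oc2c1 | intermediate
8 | 3-bromo-4,5-dihydroxybenzyl methyl sulfone (3-bromo-5-[(methylsulfonyl)methyl]benzene-1,2-diol) | CS(=O)(=O)Cc1cc(O)c(O)c(Br)c1 | intermediate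
9 | 2,3-dibromo-4,5-dihydroxybenzyl methyl sulfone (3,4-dibromo-5-[(methylsulfonyl)methyl]benzene-1,2-diol) | CS(=O)(=O)Cc1cc(O)c(O)c(Br)c1Br | intermediate
10 | 2,3,6-tribromo-4,5-dihydroxybenzyl methyl sulfone (3,4,6-tribromo-5-[(methylsulfonyl)methyl]benzene-1,2-diol) | CS(=O)(=O)Cc1c(Br)c(O)c(O)c(Br)c1Br | target

Total step count: 3. Longest linear sequence: 3 steps.

**Steps most likely to fail**

Step 1. The bromine-bearing phenoxide may hydroxymethylate sluggishly, and quinone methide 5 may condense with a second arene to diarylmethanes or oligomers faster than the sulfinate captures it. The fallback separates the two bond formations and releases 5 slowly. Starting from 1, an amine Mannich reaction with 2 and aqueous dimethylamine in ethanol at reflux should give 2-bromo-4-[(dimethylamino)methyl]-6-methoxyphenol F1, which can be purified by acid–base extraction. Heating F1 with 3 in DMF–H2O at about 100 °C should expel dimethylamine, regenerate 5 at low stationary concentration and let the sulfinate trap it, rejoining the route at 6.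

Step 3. Bromine may oxidise the catechol to an ortho-quinone, or the second substitution at the flanked C2 may stall and leave mixtures of di- and tribromides. The fallback moves one bromination ahead of the ether cleavage so that the free catechol meets only one equivalent of a mild electrophile. Starting from 6, Br2 (1.05 equiv) in AcOH should brominate C6, para to the methoxy group, and give 2,3-dibromo-4-hydroxy-5-methoxybenzyl methyl sulfone F2. BBr3 in CH2Cl2 then frees the catechol, and the route is rejoined at 9, now isolated. One equivalent of N-bromosuccinimide in MeCN at 0 °C should then place the last bromine at C2 to give 10.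

Step 2. The Lewis acid may ionise the benzylic C–S bond, with loss of methanesulfinate through a boron-bound quinone-methide-like cation, or the sulfone oxygens may sequester BBr3 and leave the ether intact. The fallback removes the methyl group oxidatively. Starting from 6, 2-iodoxybenzoic acid (IBX) in DMF at 25 °C should oxygenate the methoxy-bearing C3 and expel methanol to give 3-bromo-5-[(methylsulfonyl)methyl]cyclohexa-3,5-diene-1,2-dione F3. Reduction in the same pot with aqueous Na2S2O4 rejoins the route at 8.

**Further compounds**
F1 | step 1 | 2-bromo-4-[(dimethylamino)methyl]-6-methoxyphenol | CN(C)Cc1cc(Br)c(O)c(OC)c1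
F2 | step 3 | 2,3-dibromo-4-hydroxy-5-methoxybenzyl methyl sulfone | CS(=O)(=O)Cc1cc(OC)c(O)c(Br)c1Br
F3 | step 2 | 3-bromo-5-[(methylsulfonyl)methyl]cyclohexa-3,5-diene-1,2-dione | CS(=O)(=O)CC1=CC(=O)C(=O)C(Br)=C1
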